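**Retrosynthetic overview**
1. The cinnamate comes from Heck arylation (iodobenzene) of an acrylate, made by lipase-selective acylation of the primary alcohol with vinyl acrylate.
2. The C7 carboxyl comes from late C–H borylation at the only unhindered aryl C–H followed by carboxylation with CO2; the phenol is unmasked from its methyl ether.
3. The C1–C11 bond and the C1 stereocentre come from the key 1,2-shift: the C11 sec-alkyl group migrates from boron to C1 in a boronate built from a tetralone-derived alkenyllithium and a secondary boronic ester, followed by protodeboronation.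
4. The tetralone (the only ring formed; the arene is bought as anisole) comes from Friedel–Crafts acylation of an (R)-4-arylpentanoic acid, whose C4 centre is set by asymmetric hydrogenation (anisole + succinic anhydride, then Wittig).
5. The boronic ester comes from (S)-3-bromo-2-methylpropan-1-ol (C15 from the chiral pool), vinyl Grignard and hydroboration, then a lithiation–borylation 1,2-shift that sets C11.

Numbering used: tetralin C1 carries the side chain, C4 the methyl, C5 the oxygen, C7 the carboxyl; C11 is the side-chain carbon on C1, C15 the methyl-bearing carbon next to the CH2O group.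

Assumption: both enantiomers of sparteine and of the spiro P,N ligand are available, and the enantiomer that gives the stated configuration is used.

**Route**

Step 1
Reactants: 1 anisole; 2 succinic anhydride
Product: 4 4-(2-methoxyphenyl)-4-oxobutanoic acid, via 2-lithioanisole 3 (not isolated)
Conditions: n-BuLi, TMEDA, Et2O, 0 °C to rt; inverse addition to 2 (1.5 equiv), THF, −78 °C; aq HCl
Reagents that add atoms: none
Why: Methoxy-directed ortho-lithiation gives the aryllithium, which opens the cyclic anhydride by nucleophilic acyl substitution to the γ-keto acid (no stereocentre).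

Step 2
Reactants: 4 4-(2-methoxyphenyl)-4-oxobutanoic acid
Product: 5 4-(2-methoxyphenyl)pent-4-enoic acid
Conditions: Ph3PCH3Br (2.4 equiv), KOtBu (2.4 equiv), THF, 0 °C to rt; aq HCl
Reagents that add atoms: methyltriphenylphosphonium bromide, C[P+](c1ccccc1)(c1ccccc1)c1ccccc1.[Br-]
Why: Wittig methylenation of the aryl ketone with excess ylide (one equivalent is consumed by the acid) gives the 1,1-disubstituted alkene.

Step 3
Reactants: 5 4-(2-methoxyphenyl)pent-4-enoic acid
Product: 6 (4R)-4-(2-methoxyphenyl)pentanoic acid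
Conditions: H2 (6 atm), [Ir(cod)(L)][B(3,5-(CF3)2C6H3)4] (1 mol%, L = spiro phosphine–oxazoline ligand SIPHOX, enantiomer giving the R acid), Et3N (0.5 equiv), MeOH, rt
Reagents that add atoms: none
Why: Carboxy-directed iridium-catalysed asymmetric hydrogenation of an α-aryl-α-alkyl terminal alkene, in which the bound carboxylate and the chiral P,N ligand select the alkene face and set C4 as R.

Step 4
Reactants: 6 (4R)-4-(2-methoxyphenyl)pentanoic acid
Product: 7 (4R)-5-methoxy-4-methyl-3,4-dihydronaphthalen-1(2H)-one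
Conditions: P2O5/MeSO3H (1:10 w/w), 60 °C
Reagents that add atoms: none
Why: Intramolecular Friedel–Crafts acylation can close the six-membered ring only at the free position ortho to the side chain, and the benzylic stereocentre is not touched.

Step 5
Reactants: 7 (4R)-5-methoxy-4-methyl-3,4-dihydronaphthalen-1(2H)-one
Product: 8 (E)-N'-[(4R)-5-methoxy-4-methyl-3,4-dihydronaphthalen-1(2H)-ylidene]-2,4,6-triisopropylbenzenesulfonohydrazide
Conditions: 2,4,6-triisopropylbenzenesulfonyl hydrazide, cat. HCl, MeOH/THF, rt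
Reagents that add atoms: 2,4,6-triisopropylbenzenesulfonyl hydrazide, CC(C)c1cc(C(C)C)c(S(=O)(=O)NN)c(C(C)C)c1
Why: Acid-catalysed hydrazone condensation gives the trisylhydrazone needed for a clean Shapiro reaction.

Step 6
Reactants: 9 (2S)-3-bromo-2-methylpropan-1-ol
Product: 10 [(2S)-3-bromo-2-methylpropoxy](tert-butyl)dimethylsilane
Conditions: TBSCl, imidazole, CH2Cl2, 0 °C to rt
Reagents that add atoms: tert-butyldimethylsilyl chloride, C[Si](C)(Cl)C(C)(C)C
Why: Standard silyl protection of the primary alcohol, needed for the organometallic steps that follow.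

Step 7
Reactants: 10 [(2S)-3-bromo-2-methylpropoxy](tert-butyl)dimethylsilane; 11 vinylmagnesium bromide
Product: 12 tert-butyldimethyl{[(2R)-2-methylpent-4-en-1-yl]oxy}silane
Conditions: Fe(acac)3 (5 mol%), TMEDA, hexamethylenetetramine, THF, 0 °C
Reagents that add atoms: none
Why: Iron-catalysed Kumada-type alkyl–alkenyl cross-coupling at the primary bromide, with the stereocentre β to the reacting carbon left untouched (the descriptor changes only by priority).

Step 8
Reactants: 12 tert-butyldimethyl{[(2R)-2-methylpent-4-en-1-yl]oxy}silane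
Product: 13 tert-butyldimethyl{[(2R)-2-methyl-5-(4,4,5,5-tetramethyl-1,3,2-dioxaborolan-2-yl)pentyl]oxy}silane
Conditions: HBpin, [Ir(cod)Cl]2 (1.5 mol%), dppe (3 mol%), CH2Cl2, rt
Reagents that add atoms: pinacolborane, [H]B1OC(C)(C)C(C)(C)O1
Why: Iridium-catalysed anti-Markovnikov hydroboration of the terminal alkene gives the primary boronic ester.

Step 9
Reactants: 13 tert-butyldimethyl{[(2R)-2-methyl-5-(4,4,5,5-tetramethyl-1,3,2-dioxaborolan-2-yl)pentyl]oxy}silane
Product: 15 tert-butyldimethyl{[(2R,6S)-2-methyl-6-(4,4,5,5-tetramethyl-1,3,2-dioxaborolan-2-yl)heptyl]oxy}silane, via boronate complex 14 (not isolated)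
Conditions: ethyl N,N-diisopropylcarbamate, (+)-sparteine, s-BuLi, Et2O, −78 °C; add 13, −78 °C; MgBr2·OEt2, reflux
Reagents that add atoms: ethyl N,N-diisopropylcarbamate, CCOC(=O)N(C(C)C)C(C)C
Why: Lithiation–borylation homologation (Hoppe–Aggarwal), in which sparteine-controlled deprotonation gives a configurationally stable lithiated carbamate that adds to boron with retention, after which the alkyl group undergoes a stereospecific 1,2-metallate shift with inversion at the carbenoid carbon and sets C11 as S.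

Step 10
Reactants: 8 (E)-N'-[(4R)-5-methoxy-4-methyl-3,4-dihydronaphthalen-1(2H)-ylidene]-2,4,6-triisopropylbenzenesulfonohydrazide; 15 tert-butyldimethyl{[(2R,6S)-2-methyl-6-(4,4,5,5-tetramethyl-1,3,2-dioxaborolan-2-yl)heptyl]oxy}silane
Product: 19 (2R,6S)-6-[(1S,4R)-5-methoxy-4-methyl-1,2,3,4-tetrahydronaphthalen-1-yl]-2-methylheptan-1-ol, via alkenyllithium 16 (not isolated), via boronate complex 17 (not isolated), via tertiary boronic ester 18 (not isolated)
Conditions: n-BuLi (2.2 equiv), THF, −78 to 0 °C; 15, −78 °C; CF3CO2H (1.1 equiv), −78 °C to rt; then TBAF·3H2O, toluene, 60 °C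
Reagents that add atoms: none
Why: Proposed new method: a Shapiro reaction gives the cyclic α-aryl alkenyllithium, which forms the boronate with 15, and protonation of its nucleophilic β-carbon (C2) triggers an anti 1,2-shift of the sec-alkyl group from boron to C1 with retention at C11; because the peri methoxy group locks the C4 methyl pseudoaxial, the trans-diaxial addition mode places the migrating group on the face opposite to that methyl (C1 becomes S), and the fluoride-mediated protodeboronation of the tertiary benzylic boronic ester then proceeds with retention while the silyl ether is cleaved; the closest known reaction types are the Zweifel olefination (iodine-triggered 1,2-metallate shift of alkenyl boronates) and the acid-induced migration in alkenyl trialkylborates.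

Step 11
Reactants: 19 (2R,6S)-6-[(1S,4R)-5-methoxy-4-methyl-1,2,3,4-tetrahydronaphthalen-1-yl]-2-methylheptan-1-ol
Product: 21 (5R,8S)-8-[(2S,6R)-7-hydroxy-6-methylheptan-2-yl]-4-methoxy-5-methyl-5,6,7,8-tetrahydronaphthalene-2-carboxylic acid, via aryl boronate 20 (not isolated)
Conditions: B2pin2 (2 equiv), [Ir(OMe)(cod)]2 (1.5 mol%), dtbpy (3 mol%), THF, 80 °C; evaporate; then (IPr)CuCl (5 mol%), CsF (3 equiv), CO2 (1 atm), DMF, 90 °C; aq HCl
Reagents that add atoms: carbon dioxide, O=C=O
Why: Sterically controlled iridium-catalysed C–H borylation goes to C7, the only aryl C–H without an ortho substituent (the alcohol is carried as its borate), and the aryl boronate is then carboxylated by copper-catalysed transmetalation and CO2 insertion.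

Step 12
Reactants: 21 (5R,8S)-8-[(2S,6R)-7-hydroxy-6-methylheptan-2-yl]-4-methoxy-5-methyl-5,6,7,8-tetrahydronaphthalene-2-carboxylic acid
Product: 22 (5R,8S)-4-hydroxy-8-[(2S,6R)-7-hydroxy-6-methylheptan-2-yl]-5-methyl-5,6,7,8-tetrahydronaphthalene-2-carboxylic acid
Conditions: NaSEt (6 equiv), DMF, 130 °C; aq HCl
Reagents that add atoms: none
Why: SN2 demethylation of the aryl methyl ether by thiolate tolerates the carboxylate and the free alcohol and does not touch the stereocentres.

Step 13
Reactants: 22 (5R,8S)-4-hydroxy-8-[(2S,6R)-7-hydroxy-6-methylheptan-2-yl]-5-methyl-5,6,7,8-tetrahydronaphthalene-2-carboxylic acid; 23 vinyl acrylate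
Product: 24 (5R,8S)-8-[(2S,6R)-7-(acryloyloxy)-6-methylheptan-2-yl]-4-hydroxy-5-methyl-5,6,7,8-tetrahydronaphthalene-2-carboxylic acid
Conditions: Novozym 435 (immobilised Candida antarctica lipase B), BHT, THF, 40 °C
Reagents that add atoms: none
Why: Lipase-catalysed transesterification acylates only the primary aliphatic alcohol (phenol and aryl acid are not substrates) and is made irreversible by loss of vinyl alcohol as acetaldehyde.

Step 14
Reactants: 24 (5R,8S)-8-[(2S,6R)-7-(acryloyloxy)-6-methylheptan-2-yl]-4-hydroxy-5-methyl-5,6,7,8-tetrahydronaphthalene-2-carboxylic acid; 25 iodobenzene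
Product: 26 (5R,8S)-4-hydroxy-5-methyl-8-[(2S,6R)-6-methyl-7-{[(2E)-3-phenylprop-2-enoyl]oxy}heptan-2-yl]-5,6,7,8-tetrahydronaphthalene-2-carboxylic acid
Conditions: Pd(OAc)2 (5 mol%), P(o-tol)3 (10 mol%), Et3N (4 equiv), DMF, 90 °C
Reagents that add atoms: none
Why: Mizoroki–Heck arylation of the acrylate, where syn-insertion and syn-β-hydride elimination give the E-cinnamate, completes the target.

**Compound list**
1 | anisole | COc1ccccc1 | starting material
2 | succinic anhydride | O=C1CCC(=O)O1 | starting material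
3 | 2-lithioanisole | [Li]c1ccccc1OC | intermediate
4 | 4-(2-methoxyphenyl)-4-oxobutanoic acid | COc1ccccc1C(=O)CCC(=O)O | intermediate
5 | 4-(2-methoxyphenyl)pent-4-enoic acid | COc1ccccc1C(=C)CCC(=O)O | intermediate
6 | (4R)-4-(2-methoxyphenyl)pentanoic acid | C[C@H](CCC(=O)O)c1ccccc1OC | intermediate
7 | (4R)-5-methoxy-4-methyl-3,4-dihydronaphthalen-1(2H)-one | O=C1CC[C@@H](C)c2c(OC)cccc21 | intermediate
8 | (E)-N'-[(4R)-5-methoxy-4-methyl-3,4-dihydronaphthalen-1(2H)-ylidene]-2,4,6-triisopropylbenzenesulfonohydrazide | CC(C)c1cc(C(C)C)c(S(=O)(=O)N/N=C2\CC[C@@H](C)c3c(OC)cccc32)c(C(C)C)c1 | intermediate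
9 | (2S)-3-bromo-2-methylpropan-1-ol | C[C@H](CBr)CO | starting material
10 | [(2S)-3-bromo-2-methylpropoxy](tert-butyl)dimethylsilane | C[C@H](CBr)CO[Si](C)(C)C(C)(C)C | intermediate
11 | vinylmagnesium bromide | C=C[Mg]Br | starting material
12 | tert-butyldimethyl{[(2R)-2-methylpent-4-en-1-yl]oxy}silane | C[C@H](CC=C)CO[Si](C)(C)C(C)(C)C | intermediate
13 | tert-butyldimethyl{[(2R)-2-methyl-5-(4,4,5,5-tetramethyl-1,3,2-dioxaborolan-2-yl)pentyl]oxy}silane | C[C@H](CCCB1OC(C)(C)C(C)(C)O1)CO[Si](C)(C)C(C)(C)C | intermediate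
14 | lithium [(1R)-1-(diisopropylcarbamoyloxy)ethyl][(4R)-5-(tert-butyldimethylsilyloxy)-4-methylpentyl](pinacolato)borate | [Li+].C[C@H](CCC[B-]1(OC(C)(C)C(C)(C)O1)[C@H](C)OC(=O)N(C(C)C)C(C)C)CO[Si](C)(C)C(C)(C)C | intermediate
15 | tert-butyldimethyl{[(2R,6S)-2-methyl-6-(4,4,5,5-tetramethyl-1,3,2-dioxaborolan-2-yl)heptyl]oxy}silane | C[C@H](CCC[C@H](C)B1OC(C)(C)C(C)(C)O1)CO[Si](C)(C)C(C)(C)C | intermediate
16 | [(4R)-5-methoxy-4-methyl-3,4-dihydronaphthalen-1-yl]lithium | [Li]C1=CC[C@@H](C)c2c(OC)cccc21 | intermediate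
17 | lithium [(2S,6R)-7-(tert-butyldimethylsilyloxy)-6-methylheptan-2-yl][(4R)-5-methoxy-4-methyl-3,4-dihydronaphthalen-1-yl](pinacolato)borate | [Li+].C[C@H](CCC[C@H](C)[B-]1(OC(C)(C)C(C)(C)O1)C1=CC[C@@H](C)c2c(OC)cccc21)CO[Si](C)(C)C(C)(C)C | intermediate
18 | tert-butyl{[(2R,6S)-6-[(1S,4R)-5-methoxy-4-methyl-1-(4,4,5,5-tetramethyl-1,3,2-dioxaborolan-2-yl)-1,2,3,4-tetrahydronaphthalen-1-yl]-2-methylheptyl]oxy}dimethylsilane | C[C@H](CCC[C@H](C)[C@]1(B3OC(C)(C)C(C)(C)O3)CC[C@@H](C)c2c(OC)cccc21)CO[Si](C)(C)C(C)(C)C | intermediate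
19 | (2R,6S)-6-[(1S,4R)-5-methoxy-4-methyl-1,2,3,4-tetrahydronaphthalen-1-yl]-2-methylheptan-1-ol | C[C@H](CCC[C@H](C)[C@@H]1CC[C@@H](C)c2c(OC)cccc21)CO | intermediate
20 | 2-{[(2R,6S)-6-[(1S,4R)-5-methoxy-4-methyl-7-(4,4,5,5-tetramethyl-1,3,2-dioxaborolan-2-yl)-1,2,3,4-tetrahydronaphthalen-1-yl]-2-methylheptyl]oxy}-4,4,5,5-tetramethyl-1,3,2-dioxaborolane | C[C@H](CCC[C@H](C)[C@@H]1CC[C@@H](C)c2c(OC)cc(B3OC(C)(C)C(C)(C)O3)cc21)COB1OC(C)(C)C(C)(C)O1 | intermediate
21 | (5R,8S)-8-[(2S,6R)-7-hydroxy-6-methylheptan-2-yl]-4-methoxy-5-methyl-5,6,7,8-tetrahydronaphthalene-2-carboxylic acid | C[C@H](CCC[C@H](C)[C@@H]1CC[C@@H](C)c2c(OC)cc(C(=O)O)cc21)CO | intermediate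
22 | (5R,8S)-4-hydroxy-8-[(2S,6R)-7-hydroxy-6-methylheptan-2-yl]-5-methyl-5,6,7,8-tetrahydronaphthalene-2-carboxylic acid | C[C@H](CCC[C@H](C)[C@@H]1CC[C@@H](C)c2c(O)cc(C(=O)O)cc21)CO | intermediate
23 | vinyl acrylate | C=CC(=O)OC=C | starting material
24 | (5R,8S)-8-[(2S,6R)-7-(acryloyloxy)-6-methylheptan-2-yl]-4-hydroxy-5-methyl-5,6,7,8-tetrahydronaphthalene-2-carboxylic acid | C[C@H](CCC[C@H](C)[C@@H]1CC[C@@H](C)c2c(O)cc(C(=O)O)cc21)COC(=O)C=C | intermediate
25 | iodobenzene | Ic1ccccc1 | starting material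
26 | (5R,8S)-4-hydroxy-5-methyl-8-[(2S,6R)-6-methyl-7-{[(2E)-3-phenylprop-2-enoyl]oxy}heptan-2-yl]-5,6,7,8-tetrahydronaphthalene-2-carboxylic acid (CNP0505009.1) | C[C@H](CCC[C@H](C)[C@@H]1CC[C@@H](C)c2c(O)cc(C(=O)O)cc21)COC(=O)/C=C/c1ccccc1 | target

**Step count**
Total: 14 steps. Longest linear sequence: 10 steps (steps 1–5 and 10–14); the side-chain branch (steps 6–9) joins at step 10.

**Three steps most likely to fail**

Step 10 (the proposed new step). The risks are protonation at C1 instead of C2 (simple protodeboronation of the alkenyl group, returning 15) and modest face selectivity at C1. The fallback uses known lithiation–borylation chemistry; it sets out from 7 (with 15) and comes back at 18. Ketone 7 is reduced with BH3·SMe2 and (R)-2-methyl-CBS-oxazaborolidine to the cis alcohol (1S,4R)-5-methoxy-4-methyl-1,2,3,4-tetrahydronaphthalen-1-ol F1. This is carbamoylated (iPr2NCOCl, NaH, THF) to (1S,4R)-5-methoxy-4-methyl-1,2,3,4-tetrahydronaphthalen-1-yl N,N-diisopropylcarbamate F2. Deprotonation with s-BuLi (Et2O, −78 °C) gives the configurationally stable lithiated carbamate F3, which adds 15 with retention to give the boronate complex F4. A 1,2-shift promoted by MgBr2/MeOH then expels the carbamate, so boron takes the place of oxygen and the sec-alkyl group the place of hydrogen, giving 18. Compound 18 is then treated with TBAF·3H2O as in step 10 to reach 19. Here C1 is set by reagent control from the carbinol configuration.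

Step 11. The risk lies in the one-pot switch from borylation to copper carboxylation on a hindered, doubly borylated substrate. The fallback sets out from 19 and comes back at 21. The borylation is run alone and, after aqueous work-up, (2R,6S)-6-[(1S,4R)-5-methoxy-4-methyl-7-(4,4,5,5-tetramethyl-1,3,2-dioxaborolan-2-yl)-1,2,3,4-tetrahydronaphthalen-1-yl]-2-methylheptan-1-ol F5 is isolated. Bromodeboronation with CuBr2 in MeOH/H2O at 80 °C gives (2R,6S)-6-[(1S,4R)-7-bromo-5-methoxy-4-methyl-1,2,3,4-tetrahydronaphthalen-1-yl]-2-methylheptan-1-ol F6. Hydroxycarbonylation (Pd(OAc)2, Xantphos, CO 1 atm, K2CO3, DMF/H2O, 80 °C) then gives 21.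

Step 3. The ortho-methoxy group may lower the enantioselectivity of the directed hydrogenation. The fallback takes C4 from the chiral pool; it sets out from 3 and comes back at 6. Aryllithium 3 is transmetalated with MgBr2·OEt2 to 2-methoxyphenylmagnesium bromide F7. With CuI (10 mol%) this opens (S)-β-butyrolactone by SN2 attack at the methyl-bearing carbon (inversion) to give (3R)-3-(2-methoxyphenyl)butanoic acid F8. Arndt–Eistert homologation follows: (COCl)2 with cat. DMF gives (3R)-3-(2-methoxyphenyl)butanoyl chloride F9, and CH2N2 gives (4R)-1-diazo-4-(2-methoxyphenyl)pentan-2-one F10. AgO2CPh, Et3N in THF/H2O then effects the Wolff rearrangement through (4R)-4-(2-methoxyphenyl)pent-1-en-1-one F11, which water traps as 6. The stereocentre is not the migrating carbon and is unaffected.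

**Further compounds**
F1 | step 10 | (1S,4R)-5-methoxy-4-methyl-1,2,3,4-tetrahydronaphthalen-1-ol | O[C@H]1CC[C@@H](C)c2c(OC)cccc21
F2 | step 10 | (1S,4R)-5-methoxy-4-methyl-1,2,3,4-tetrahydronaphthalen-1-yl N,N-diisopropylcarbamate | CC(C)N(C(C)C)C(=O)O[C@H]1CC[C@@H](C)c2c(OC)cccc21
F3 | step 10 | (1S,4R)-1-lithio-5-methoxy-4-methyl-1,2,3,4-tetrahydronaphthalen-1-yl N,N-diisopropylcarbamate | CC(C)N(C(C)C)C(=O)O[C@@]1([Li])CC[C@@H](C)c2c(OC)cccc21
F4 | step 10 | lithium [(1S,4R)-1-(diisopropylcarbamoyloxy)-5-methoxy-4-methyl-1,2,3,4-tetrahydronaphthalen-1-yl][(2S,6R)-7-(tert-butyldimethylsilyloxy)-6-methylheptan-2-yl](pinacolato)borate | [Li+].CC(C)N(C(C)C)C(=O)O[C@@]1([B-]3(OC(C)(C)C(C)(C)O3)[C@@H](C)CCC[C@@H](C)CO[Si](C)(C)C(C)(C)C)CC[C@@H](C)c2c(OC)cccc21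
F5 | step 11 | (2R,6S)-6-[(1S,4R)-5-methoxy-4-methyl-7-(4,4,5,5-tetramethyl-1,3,2-dioxaborolan-2-yl)-1,2,3,4-tetrahydronaphthalen-1-yl]-2-methylheptan-1-ol | C[C@H](CCC[C@H](C)[C@@H]1CC[C@@H](C)c2c(OC)cc(B3OC(C)(C)C(C)(C)O3)cc21)CO
F6 | step 11 | (2R,6S)-6-[(1S,4R)-7-bromo-5-methoxy-4-methyl-1,2,3,4-tetrahydronaphthalen-1-yl]-2-methylheptan-1-ol | C[C@H](CCC[C@H](C)[C@@H]1CC[C@@H](C)c2c(OC)cc(Br)cc21)CO
F7 | step 3 | 2-methoxyphenylmagnesium bromide | COc1ccccc1[Mg]Br
F8 | step 3 | (3R)-3-(2-methoxyphenyl)butanoic acid | C[C@H](CC(=O)O)c1ccccc1OC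
F9 | step 3 | (3R)-3-(2-methoxyphenyl)butanoyl chloride | C[C@H](CC(=O)Cl)c1ccccc1OC
F10 | step 3 | (4R)-1-diazo-4-(2-methoxyphenyl)pentan-2-one | C[C@H](CC(=O)C=[N+]=[N-])c1ccccc1OC
F11 | step 3 | (4R)-4-(2-methoxyphenyl)pent-1-en-1-one | C[C@H](CC=C=O)c1ccccc1OC
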